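The 2,4-disubstituted furan is cut across its C3=C4 bond (O1, aryl on C2, side chain on C4), which splits the ring into a racemic aryl vinyl carbinol (C2, C3) and an enantiopure 2-substituted acrolein acetal (C4, C5). Joined as a mixed ethyl acetal, the halves form a diene whose vinyl and 1,1-disubstituted alkenes are closed by ruthenium-catalysed metathesis; a trace of acid then strips ethanol from the 2-ethoxy-2,5-dihydrofuran, so the aromatic ring appears without isolation of the intermediate. Regiochemistry is thus decided by the two building blocks, and the single stereocentre, set earlier by oxazaborolidine reduction and carried as the isovalerate, stays untouched. Buffered fluoride finally frees the hydroquinone.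

Key step: step 8

Remark: carbinol 14 is used as the racemate, and 16 and 17 as epimer mixtures at the acetal and benzylic carbons, because both centres disappear in step 8; their SMILES leave these centres undefined. The ester carbon is (R) in 8, 10, 15, 16, 17, 18 and 19, since the alkenyl or furyl carbon outranks the prenyl CH2 throughout.

Step 1
Reactants: 1 4-methylpent-3-enoic acid
Product: 3 N-methoxy-N,4-dimethylpent-3-enamide, via acyl imidazolide 2 (not isolated)
Conditions: CDI (1.1 equiv), CH2Cl2, 0 °C to rt; then MeNH(OMe)·HCl (1.3 equiv), rt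
Reagents that add atoms: N,O-dimethylhydroxylamine hydrochloride, CNOC.Cl
Why: Carbonyldiimidazole converts the acid into acyl imidazolide 2 without strong base, so the beta,gamma-alkene should not drift into conjugation, and aminolysis by the hydroxylamine gives the Weinreb amide (CDI amide coupling).

Step 2
Reactants: 4 2-bromo-3,3-diethoxyprop-1-ene (2-bromoacrolein diethyl acetal); 3 N-methoxy-N,4-dimethylpent-3-enamide
Product: 7 2-(diethoxymethyl)-6-methylhepta-1,5-dien-3-one, via vinyllithium 5 (not isolated), via tetrahedral lithium adduct 6 (not isolated)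
Conditions: 4 (1.3 equiv), t-BuLi (1.95 equiv per 4), Et2O, −78 °C; then 3 in THF, −78 °C; AcOH in THF at −78 °C, then water
Reagents that add atoms: none
Why: Bromine-lithium exchange gives vinyllithium 5, a known alpha-anion equivalent of acrolein that must be kept cold, and its addition to 3 stops at the chelated adduct 6 (Weinreb ketone synthesis), so the enolisable beta,gamma-unsaturated enone is released only by the cold acidic quench and neither over-addition nor alkene migration should occur.

Step 3
Reactants: 7 2-(diethoxymethyl)-6-methylhepta-1,5-dien-3-one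
Product: 8 (3R)-2-(diethoxymethyl)-6-methylhepta-1,5-dien-3-ol
Conditions: (S)-Me-CBS oxazaborolidine, i.e. (3aS)-1-methyl-3,3-diphenyltetrahydro-1H,3H-pyrrolo[1,2-c][1,3,2]oxazaborole (0.2 equiv), catecholborane (1.5 equiv), toluene, −78 °C; MeOH, then aqueous NaOH wash
Reagents that add atoms: none
Why: Corey-Bakshi-Shibata reduction, in which the ketone binds the ring boron through the oxygen lone pair on the side of the smaller CH2 group, the alpha-branched alkenyl group acts as the large substituent, and the nitrogen-bound catecholborane delivers hydride intramolecularly to the Si face to set the (R) carbinol centre, while the cold conditions should avoid hydroboration of the alkenes and 1,4-reduction.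

Step 4
Reactants: 8 (3R)-2-(diethoxymethyl)-6-methylhepta-1,5-dien-3-ol; 9 3-methylbutanoyl chloride (isovaleryl chloride)
Product: 10 (3R)-2-(diethoxymethyl)-6-methylhepta-1,5-dien-3-yl 3-methylbutanoate
Conditions: pyridine (3 equiv), 4-(dimethylamino)pyridine (0.1 equiv), CH2Cl2, 0 °C to rt
Reagents that add atoms: none
Why: Acylation of the secondary allylic alcohol by the acid chloride under nucleophilic catalysis by 4-(dimethylamino)pyridine takes place at oxygen, so the C-O bond and the (R) configuration are retained, and the basic medium keeps the diethyl acetal intact.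

Step 5
Reactants: 11 2,5-dihydroxybenzaldehyde
Product: 12 2,5-bis(tert-butyldimethylsilyloxy)benzaldehyde
Conditions: TBSCl (2.5 equiv), imidazole (5 equiv), DMF, rt
Reagents that add atoms: tert-butyldimethylsilyl chloride, CC(C)(C)[Si](C)(C)Cl
Why: Imidazole-promoted silylation of both phenols (Corey silyl ether formation), with excess reagent to compensate for the hydrogen-bonded ortho phenol.

Step 6
Reactants: 12 2,5-bis(tert-butyldimethylsilyloxy)benzaldehyde; 13 vinylmagnesium bromide
Product: 14 rac-1-[2,5-bis(tert-butyldimethylsilyloxy)phenyl]prop-2-en-1-ol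
Conditions: 13 (1.2 equiv), THF, −78 °C; AcOH (1.5 equiv) at −78 °C, then water
Reagents that add atoms: none
Why: Grignard 1,2-addition to the aldehyde gives the benzylic allylic alcohol as a racemate, which suffices because this centre is erased in step 8, and the cold acetic acid quench protonates the magnesium alkoxide before the ortho silyl group can migrate to it.

Step 7
Reactants: 10 (3R)-2-(diethoxymethyl)-6-methylhepta-1,5-dien-3-yl 3-methylbutanoate; 14 rac-1-[2,5-bis(tert-butyldimethylsilyloxy)phenyl]prop-2-en-1-ol
Product: 16 (3R)-2-[({1-[2,5-bis(tert-butyldimethylsilyloxy)phenyl]prop-2-en-1-yl}oxy)(ethoxy)methyl]-6-methylhepta-1,5-dien-3-yl 3-methylbutanoate, via collidinium triflate 15 (not isolated)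
Conditions: TESOTf (1.3 equiv), 2,4,6-collidine (3 equiv), CH2Cl2, 0 °C; then 14 (1.5 equiv), 0 °C to rt
Reagents that add atoms: none
Why: Triethylsilyl triflate with collidine removes one ethoxy group of the aldehyde-derived acetal and holds the cation as N-(1-ethoxyalkyl)collidinium salt 15, which the added alcohol displaces at the acetal carbon (collidinium-mediated acetal exchange) under non-acidic conditions that should spare the ester, the aryl silyl ethers and the ionisable benzylic allylic alcohol.

Step 8
Reactants: 16 mixed ethyl acetal diene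
Product: 18 (1R)-1-{5-[2,5-bis(tert-butyldimethylsilyloxy)phenyl]furan-3-yl}-4-methylpent-3-en-1-yl 3-methylbutanoate, via 2-ethoxy-2,5-dihydrofuran 17 (not isolated)
Conditions: RuCl2(=CH-C6H4-2-OiPr)(SIMes) (second-generation Hoveyda-Grubbs catalyst; SIMes = 1,3-dimesitylimidazolidin-2-ylidene; 5-10 mol %), degassed 1,2-dichloroethane (0.01 M), 60 °C; then pyridinium p-toluenesulfonate (0.2 equiv), rt
Reagents that add atoms: none
Why: The ruthenium benzylidene exchanges onto the monosubstituted vinyl group of 16, the new alkylidene adds across the 1,1-disubstituted alkene through a ruthenacyclobutane, and cycloreversion releases ethene while forming the endocyclic C3=C4 bond of 17 (ring-closing alkene metathesis). The closest known reaction type is the metathesis of mixed allylic acetals to 2-alkoxy-2,5-dihydrofurans followed by acid-promoted loss of the alcohol. The one ring is closed as a five-membered ring by metathesis between two alkene carbons already tethered through the C2-O1-C5 acetal linkage, the most favourable ring size for this reaction. No stereocentre is created: protonation of the ethoxy group gives a cyclic oxocarbenium ion, loss of the benzylic C2 proton aromatises it, and the acetal and benzylic centres vanish, so all epimers of 16 should converge on 18 while the (R) ester carbon is a spectator. The step needs chemoselectivity among three alkenes, which the substrate secures because the prenyl alkene is trisubstituted and sluggish toward the catalyst and could only close a cyclobutene or an eight-membered cyclic acetal, while high dilution suppresses intermolecular metathesis at the vinyl group. The buffered acid is weak enough to leave the furylic isovalerate and the aryl silyl ethers in place.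

Step 9
Reactants: 18 bis(tert-butyldimethylsilyl) ether of the target
Product: 19 (1R)-1-[5-(2,5-dihydroxyphenyl)furan-3-yl]-4-methylpent-3-en-1-yl 3-methylbutanoate
Conditions: TBAF (2.5 equiv), AcOH (3 equiv), degassed THF, 0 °C, argon; degassed pH 6 buffer work-up
Reagents that add atoms: none
Why: Fluoride cleaves the aryl O-Si bonds rapidly (fluoride desilylation), acetic acid buffers the phenoxides so that neither ester cleavage nor acyl transfer should occur, exclusion of air protects the hydroquinone from oxidation to the quinone, and the stereocentre is not involved.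

Compound list
1 | 4-methylpent-3-enoic acid | CC(C)=CCC(=O)O | starting material
2 | 1-(4-methylpent-3-enoyl)imidazole (acyl imidazolide, not isolated) | CC(C)=CCC(=O)n1ccnc1 | intermediate
3 | N-methoxy-N,4-dimethylpent-3-enamide (Weinreb amide) | CC(C)=CCC(=O)N(C)OC | intermediate
4 | 2-bromo-3,3-diethoxyprop-1-ene (2-bromoacrolein diethyl acetal) | C=C(Br)C(OCC)OCC | starting material
5 | (3,3-diethoxyprop-1-en-2-yl)lithium (vinyllithium, not isolated) | [Li]C(=C)C(OCC)OCC | intermediate
6 | lithium 2-(diethoxymethyl)-3-[methoxy(methyl)amino]-6-methylhepta-1,5-dien-3-olate (tetrahedral adduct, not isolated) | CC(C)=CCC(O[Li])(N(C)OC)C(=C)C(OCC)OCC | intermediate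
7 | 2-(diethoxymethyl)-6-methylhepta-1,5-dien-3-one | CC(C)=CCC(=O)C(=C)C(OCC)OCC | intermediate
8 | (3R)-2-(diethoxymethyl)-6-methylhepta-1,5-dien-3-ol | CC(C)=CC[C@@H](O)C(=C)C(OCC)OCC | intermediate
9 | 3-methylbutanoyl chloride (isovaleryl chloride) | CC(C)CC(=O)Cl | starting material
10 | (3R)-2-(diethoxymethyl)-6-methylhepta-1,5-dien-3-yl 3-methylbutanoate | CC(C)=CC[C@@H](OC(=O)CC(C)C)C(=C)C(OCC)OCC | intermediate
11 | 2,5-dihydroxybenzaldehyde | O=Cc1cc(O)ccc1O | starting material
12 | 2,5-bis(tert-butyldimethylsilyloxy)benzaldehyde | O=Cc1cc(O[Si](C)(C)C(C)(C)C)ccc1O[Si](C)(C)C(C)(C)C | intermediate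
13 | vinylmagnesium bromide | C=C[Mg]Br | starting material
14 | rac-1-[2,5-bis(tert-butyldimethylsilyloxy)phenyl]prop-2-en-1-ol | C=CC(O)c1cc(O[Si](C)(C)C(C)(C)C)ccc1O[Si](C)(C)C(C)(C)C | intermediate
15 | 1-[(3R)-1-ethoxy-6-methyl-2-methylidene-3-(3-methylbutanoyloxy)hept-5-en-1-yl]-2,4,6-trimethylpyridinium trifluoromethanesulfonate (epimers at the N,O-acetal carbon, not isolated) | CC(C)=CC[C@@H](OC(=O)CC(C)C)C(=C)C(OCC)[n+]1c(C)cc(C)cc1C.[O-]S(=O)(=O)C(F)(F)F | intermediate
16 | (3R)-2-[({1-[2,5-bis(tert-butyldimethylsilyloxy)phenyl]prop-2-en-1-yl}oxy)(ethoxy)methyl]-6-methylhepta-1,5-dien-3-yl 3-methylbutanoate (mixed ethyl acetal diene, epimer mixture at the acetal and benzylic carbons) | CC(C)=CC[C@@H](OC(=O)CC(C)C)C(=C)C(OCC)OC(C=C)c1cc(O[Si](C)(C)C(C)(C)C)ccc1O[Si](C)(C)C(C)(C)C | intermediate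
17 | (1R)-1-{5-[2,5-bis(tert-butyldimethylsilyloxy)phenyl]-2-ethoxy-2,5-dihydrofuran-3-yl}-4-methylpent-3-en-1-yl 3-methylbutanoate (epimer mixture at ring C2 and C5, not isolated) | CC(C)=CC[C@@H](OC(=O)CC(C)C)C1=CC(c2cc(O[Si](C)(C)C(C)(C)C)ccc2O[Si](C)(C)C(C)(C)C)OC1OCC | intermediate
18 | (1R)-1-{5-[2,5-bis(tert-butyldimethylsilyloxy)phenyl]furan-3-yl}-4-methylpent-3-en-1-yl 3-methylbutanoate | CC(C)=CC[C@@H](OC(=O)CC(C)C)c1coc(-c2cc(O[Si](C)(C)C(C)(C)C)ccc2O[Si](C)(C)C(C)(C)C)c1 | intermediate
19 | (1R)-1-[5-(2,5-dihydroxyphenyl)furan-3-yl]-4-methylpent-3-en-1-yl 3-methylbutanoate (CNP0296263.1) | CC(C)=CC[C@@H](OC(=O)CC(C)C)c1coc(-c2cc(O)ccc2O)c1 | target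

Total step count: 9.
Longest linear sequence: 7 steps (steps 1, 2, 3, 4, 7, 8, 9, from 4-methylpent-3-enoic acid).

Steps most likely to fail

1. Step 8. Ring closure onto the 1,1-disubstituted alkene, which is flanked by the acetal carbon and the acyloxy-bearing carbon, may be slower than catalyst decay. Isomerisation of the allyl ether or intermolecular metathesis at the vinyl group could then take over. During aromatisation, ionisation at the furylic ester carbon is a second way to lose material or optical purity. Fallback: the aryl group is attached to a purchased furan by cross-coupling; it sets out from Weinreb amide 3 and comes back to the route at 18. Furan-3-yllithium F1 (3-bromofuran, n-BuLi, THF, −78 °C) is acylated by 3 to give 1-(furan-3-yl)-4-methylpent-3-en-1-one F2. Reduction under the conditions of step 3, with the furyl ring as the large group, should give (1R)-1-(furan-3-yl)-4-methylpent-3-en-1-ol F3. Acylation with 9 as in step 4 gives (1R)-1-(furan-3-yl)-4-methylpent-3-en-1-yl 3-methylbutanoate F4. Iridium-catalysed C-H borylation ([Ir(OMe)(cod)]2, 4,4'-di-tert-butyl-2,2'-bipyridine, B2pin2, THF, 50 °C) should go to the unhindered alpha carbon C5 and give the pinacol boronate (1R)-4-methyl-1-[5-(4,4,5,5-tetramethyl-1,3,2-dioxaborolan-2-yl)furan-3-yl]pent-3-en-1-yl 3-methylbutanoate F5. Suzuki-Miyaura coupling of F5 with 2-bromo-1,4-bis(tert-butyldimethylsilyloxy)benzene F6 (made from 2-bromohydroquinone, TBSCl and imidazole), using Pd(OAc)2, 2-dicyclohexylphosphino-2',6'-dimethoxybiphenyl and K3PO4 in THF/water at 40 °C, gives 18.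

2. Step 7. Residual silyl triflate may silylate carbinol 14. The neighbouring isovalerate carbonyl may take part in the cationic intermediate and scramble the acyl group. The alcohol may also attack the alkene terminus of the allylic cation and not the acetal carbon. Fallback: the exchange is done in two stages through an alpha-chloro ether under basic conditions; it sets out from 10 and comes back at 16. Acetyl chloride with catalytic ZnCl2 (CH2Cl2, 0 °C) replaces one ethoxy group by chloride to give (3R)-2-[chloro(ethoxy)methyl]-6-methylhepta-1,5-dien-3-yl 3-methylbutanoate F7. F7 is used crude and alkylates 14 in the presence of i-Pr2NEt (CH2Cl2, 0 °C to rt) to give 16.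

3. Step 2. Vinyllithium 5 may lose lithium ethoxide if the temperature rises. Amide 3 may be deprotonated at its doubly activated methylene in place of addition. The beta,gamma-alkene of the product may move into conjugation during work-up. Fallback: the carbon-carbon bond is made by a chromium-mediated addition to an aldehyde, with no strongly basic organometallic, followed by oxidation; it sets out from 3 and 4 and comes back at 7. i-Bu2AlH (toluene, −78 °C) reduces 3 to 4-methylpent-3-enal F8. Nozaki-Hiyama-Kishi coupling of 4 with F8 (CrCl2, catalytic NiCl2, DMF, rt) gives racemic 2-(diethoxymethyl)-6-methylhepta-1,5-dien-3-ol F9. Dess-Martin periodinane buffered with NaHCO3 (CH2Cl2, 0 °C) oxidises F9 to 7.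

Further compounds
F1 | step 8 | furan-3-yllithium | [Li]c1ccoc1
F2 | step 8 | 1-(furan-3-yl)-4-methylpent-3-en-1-one | CC(C)=CCC(=O)c1ccoc1
F3 | step 8 | (1R)-1-(furan-3-yl)-4-methylpent-3-en-1-ol | CC(C)=CC[C@@H](O)c1ccoc1
F4 | step 8 | (1R)-1-(furan-3-yl)-4-methylpent-3-en-1-yl 3-methylbutanoate | CC(C)=CC[C@@H](OC(=O)CC(C)C)c1ccoc1
F5 | step 8 | (1R)-4-methyl-1-[5-(4,4,5,5-tetramethyl-1,3,2-dioxaborolan-2-yl)furan-3-yl]pent-3-en-1-yl 3-methylbutanoate | CC(C)=CC[C@@H](OC(=O)CC(C)C)c1coc(B2OC(C)(C)C(C)(C)O2)c1
F6 | step 8 | 2-bromo-1,4-bis(tert-butyldimethylsilyloxy)benzene | Brc1cc(O[Si](C)(C)C(C)(C)C)ccc1O[Si](C)(C)C(C)(C)C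
F7 | step 7 | (3R)-2-[chloro(ethoxy)methyl]-6-methylhepta-1,5-dien-3-yl 3-methylbutanoate | CC(C)=CC[C@@H](OC(=O)CC(C)C)C(=C)C(Cl)OCC
F8 | step 2 | 4-methylpent-3-enal | CC(C)=CCC=O
F9 | step 2 | rac-2-(diethoxymethyl)-6-methylhepta-1,5-dien-3-ol | CC(C)=CCC(O)C(=C)C(OCC)OCC
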